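**Retrosynthetic overview**
1. Target 53 ⇒ C10–O ester bond (Yamaguchi, then Si–O cleavage) ⇒ iridolactone diol 27 + dienoic acid 50.
2. Acid 50 ⇒ key C9–C10 bond by intermolecular aldol addition of the ester enolate of 43 to acrolein; C7=C8 by ring-closing metathesis; C9=C10 by E1cB; all-cis cyclopentane 37 from (R)-pulegone (Favorskii contraction, enol triflate/Negishi, face-selective hydrogenation).
3. Lactone 27 ⇒ δ-lactone closed last, after α-methylenation of aldehyde 22 (C4=C11); C1 delivered to C9 by a silicon-tethered radical cyclisation from the C8 oxygen; C8 set by anti addition to α-silyloxy enone 7 (carbonyl allylation/oxidative transposition of 4).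
4. Ring order: acid half, cyclopentane (chiral pool) → cycloheptadiene; lactone half, cyclopentane (chiral pool) → temporary oxasilolane → pyranone; the halves are joined last.

Assumption: the SMILES is taken as drawn, i.e. the (4aR,6S,7S,7aR)-lactone esterified with the (3R,3aR,8aS)-acid; iridoid (C1–C11) and guaiane (C1–C15) numbering is used in the comments.

**Route**

Step 1
Reactants: 1 (1S,4R)-cis-4-acetoxycyclopent-2-en-1-ol
Product: 2 (1R,4S)-4-{[tert-butyl(dimethyl)silyl]oxy}cyclopent-2-en-1-yl acetate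
Conditions: TBSCl, imidazole, DMF, 0 °C → rt
Reagents that add atoms: tert-butyldimethylsilyl chloride, CC(C)(C)[Si](C)(C)Cl
Why: Imidazole-promoted silylation of the free allylic alcohol; no stereocentre is touched.

Step 2
Reactants: 2 (1R,4S)-4-{[tert-butyl(dimethyl)silyl]oxy}cyclopent-2-en-1-yl acetate
Product: 3 (1R,4S)-4-{[tert-butyl(dimethyl)silyl]oxy}cyclopent-2-en-1-ol
Conditions: K2CO3 (cat.), MeOH, 0 °C
Reagents that add atoms: none
Why: Base-catalysed transesterification removes only the acetate; the TBS ether and both stereocentres are untouched.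

Step 3
Reactants: 3 (1R,4S)-4-{[tert-butyl(dimethyl)silyl]oxy}cyclopent-2-en-1-ol
Product: 4 (4S)-4-{[tert-butyl(dimethyl)silyl]oxy}cyclopent-2-en-1-one
Conditions: activated MnO2, CH2Cl2, rt
Reagents that add atoms: none
Why: Neutral allylic oxidation gives the enone without β-elimination of the silyloxy group; the remaining (S) centre is the future C7.

Step 4
Reactants: 4 (4S)-4-{[tert-butyl(dimethyl)silyl]oxy}cyclopent-2-en-1-one; 5 allylmagnesium bromide
Product: 6 (1R,4S)-4-{[tert-butyl(dimethyl)silyl]oxy}-1-(prop-2-en-1-yl)cyclopent-2-en-1-ol (major C1 epimer)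
Conditions: THF, −78 °C; aq. NH4Cl
Reagents that add atoms: none
Why: Carbonyl allylation (Grignard 1,2-addition) forms the C4–C5 bond, mainly anti to OTBS; the new carbinol centre is erased in step 5.

Step 5
Reactants: 6 (1R,4S)-4-{[tert-butyl(dimethyl)silyl]oxy}-1-(prop-2-en-1-yl)cyclopent-2-en-1-ol
Product: 7 (5S)-5-{[tert-butyl(dimethyl)silyl]oxy}-3-(prop-2-en-1-yl)cyclopent-2-en-1-one
Conditions: PCC, SiO2, CH2Cl2, rt
Reagents that add atoms: none
Why: Dauben–Babler oxidative transposition ([3,3] shift of the chromate ester, then oxidation) moves the oxygen to C8 next to the silyloxy carbon; the non-basic medium leaves C7 intact.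

Step 6
Reactants: 8 (4-methoxyphenyl)methanol; 9 tributyl(iodomethyl)stannane
Product: 11 tributyl{[(4-methoxyphenyl)methoxy]methyl}stannane, via sodium (4-methoxyphenyl)methanolate 10 (not isolated)
Conditions: NaH, THF/DMF, 0 °C; then 9, rt
Reagents that add atoms: none
Why: Williamson ether synthesis (SN2 at the iodomethyl carbon) gives the Still-type α-alkoxymethylstannane.

Step 7
Reactants: 7 (5S)-5-{[tert-butyl(dimethyl)silyl]oxy}-3-(prop-2-en-1-yl)cyclopent-2-en-1-one; 11 tributyl{[(4-methoxyphenyl)methoxy]methyl}stannane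
Product: 13 (1S,5S)-5-{[tert-butyl(dimethyl)silyl]oxy}-1-{[(4-methoxyphenyl)methoxy]methyl}-3-(prop-2-en-1-yl)cyclopent-2-en-1-ol, via PMB-oxymethyllithium 12 (not isolated)
Conditions: 11, n-BuLi, THF, −78 °C; then 7, −78 °C; AcOH quench at −78 °C
Reagents that add atoms: none
Why: Sn–Li exchange (Still) gives the α-alkoxymethyllithium, which adds 1,2 to the enone anti to the adjacent OTBS group, so C8 carries CH2OPMB trans and OH cis to the C7 oxygen.

Step 8
Reactants: 13 (1S,5S)-5-{[tert-butyl(dimethyl)silyl]oxy}-1-{[(4-methoxyphenyl)methoxy]methyl}-3-(prop-2-en-1-yl)cyclopent-2-en-1-ol; 14 (bromomethyl)chlorodimethylsilane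
Product: 15 (bromomethyl)({(1S,5S)-5-{[tert-butyl(dimethyl)silyl]oxy}-1-{[(4-methoxyphenyl)methoxy]methyl}-3-(prop-2-en-1-yl)cyclopent-2-en-1-yl}oxy)dimethylsilane
Conditions: Et3N, DMAP (cat.), CH2Cl2, 0 °C → rt
Reagents that add atoms: none
Why: Silylation of the tertiary allylic alcohol installs the Stork–Nishiyama one-carbon tether on the C8 oxygen.

Step 9
Reactants: 15 (bromomethyl)({(1S,5S)-5-{[tert-butyl(dimethyl)silyl]oxy}-1-{[(4-methoxyphenyl)methoxy]methyl}-3-(prop-2-en-1-yl)cyclopent-2-en-1-yl}oxy)dimethylsilane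
Product: 16 (3aR,4R,6S,6aS)-6-{[tert-butyl(dimethyl)silyl]oxy}-6a-{[(4-methoxyphenyl)methoxy]methyl}-2,2-dimethyl-4-(prop-2-en-1-yl)hexahydro-2H-cyclopenta[d][1,2]oxasilole
Conditions: Bu3SnH (slow addition), AIBN (cat.), PhH (0.01 M), 80 °C
Reagents that add atoms: none
Why: Stork–Nishiyama radical cyclisation: the tethered CH2 radical closes 5-exo on C9 and can only do so cis to the C8 oxygen (this carbon becomes C1); the tertiary C5 radical then takes H from the exo face of the cis-fused bicycle, leaving allyl cis to the new CH2.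

Step 10
Reactants: 16 (3aR,4R,6S,6aS)-6-{[tert-butyl(dimethyl)silyl]oxy}-6a-{[(4-methoxyphenyl)methoxy]methyl}-2,2-dimethyl-4-(prop-2-en-1-yl)hexahydro-2H-cyclopenta[d][1,2]oxasilole
Product: 17 (1S,2S,3R,5S)-5-{[tert-butyl(dimethyl)silyl]oxy}-2-(hydroxymethyl)-1-{[(4-methoxyphenyl)methoxy]methyl}-3-(prop-2-en-1-yl)cyclopentan-1-ol
Conditions: 30% H2O2, KF, KHCO3, THF/MeOH, rt
Reagents that add atoms: hydrogen peroxide, OO
Why: Tamao–Fleming oxidation turns the C–Si bond into C–OH with retention and frees the tertiary alcohol.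

Step 11
Reactants: 17 (1S,2S,3R,5S)-5-{[tert-butyl(dimethyl)silyl]oxy}-2-(hydroxymethyl)-1-{[(4-methoxyphenyl)methoxy]methyl}-3-(prop-2-en-1-yl)cyclopentan-1-ol
Product: 20 methyl (1R,2S,3S,5R)-3-{[tert-butyl(dimethyl)silyl]oxy}-2-hydroxy-2-{[(4-methoxyphenyl)methoxy]methyl}-5-(prop-2-en-1-yl)cyclopentane-1-carboxylate, via aldehyde 18 (not isolated), via carboxylic acid 19 (not isolated)
Conditions: TEMPO (cat.), PhI(OAc)2, MeCN/H2O, rt; then TMSCHN2, PhMe/MeOH, 0 °C
Reagents that add atoms: water, O; (trimethylsilyl)diazomethane, C[Si](C)(C)C=[N+]=[N-]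
Why: The oxoammonium oxidation takes only the primary alcohol (through the aldehyde hydrate) to the acid, which is methylated at once; the near-neutral medium does not epimerise C9.

Step 12
Reactants: 20 methyl (1R,2S,3S,5R)-3-{[tert-butyl(dimethyl)silyl]oxy}-2-hydroxy-2-{[(4-methoxyphenyl)methoxy]methyl}-5-(prop-2-en-1-yl)cyclopentane-1-carboxylate
Product: 22 methyl (1R,2S,3S,5S)-3-{[tert-butyl(dimethyl)silyl]oxy}-2-hydroxy-2-{[(4-methoxyphenyl)methoxy]methyl}-5-(2-oxoethyl)cyclopentane-1-carboxylate, via vicinal diol 21 (not isolated)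
Conditions: OsO4 (cat.), NaIO4, 2,6-lutidine, dioxane/H2O, rt
Reagents that add atoms: sodium periodate, [Na+].[O-]I(=O)(=O)=O
Why: Lemieux–Johnson cleavage of the only alkene gives the C3 aldehyde; no stereocentre is involved (the descriptor at the ring carbon changes only through priorities).

Step 13
Reactants: 22 methyl (1R,2S,3S,5S)-3-{[tert-butyl(dimethyl)silyl]oxy}-2-hydroxy-2-{[(4-methoxyphenyl)methoxy]methyl}-5-(2-oxoethyl)cyclopentane-1-carboxylate; 23 formaldehyde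
Product: 24 methyl (1R,2S,3S,5R)-3-{[tert-butyl(dimethyl)silyl]oxy}-2-hydroxy-2-{[(4-methoxyphenyl)methoxy]methyl}-5-(3-oxoprop-1-en-2-yl)cyclopentane-1-carboxylate
Conditions: 37% aq. CH2O, pyrrolidine (cat.), EtCO2H (cat.), i-PrOH, 45 °C
Reagents that add atoms: none
Why: Amine-catalysed Mannich-type α-methylenation of the aldehyde introduces C11 as the C4 methylidene; the carbon that reacts becomes sp2.

Step 14
Reactants: 24 methyl (1R,2S,3S,5R)-3-{[tert-butyl(dimethyl)silyl]oxy}-2-hydroxy-2-{[(4-methoxyphenyl)methoxy]methyl}-5-(3-oxoprop-1-en-2-yl)cyclopentane-1-carboxylate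
Product: 26 (4aR,6S,7S,7aR)-6-{[tert-butyl(dimethyl)silyl]oxy}-7-hydroxy-7-{[(4-methoxyphenyl)methoxy]methyl}-4-methylidenehexahydrocyclopenta[c]pyran-1(3H)-one, via hydroxy ester 25 (not isolated)
Conditions: NaBH4, CeCl3·7H2O, MeOH, −20 °C; work-up; then PPTS (cat.), PhMe, 60 °C
Reagents that add atoms: none
Why: Luche 1,2-reduction of the enal gives the allylic alcohol, which lactonises onto the cis ester (acid-catalysed transesterification) to the cis-fused δ-lactone; no stereocentre is affected.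

Step 15
Reactants: 26 (4aR,6S,7S,7aR)-6-{[tert-butyl(dimethyl)silyl]oxy}-7-hydroxy-7-{[(4-methoxyphenyl)methoxy]methyl}-4-methylidenehexahydrocyclopenta[c]pyran-1(3H)-one
Product: 27 (4aR,6S,7S,7aR)-6-{[tert-butyl(dimethyl)silyl]oxy}-7-hydroxy-7-(hydroxymethyl)-4-methylidenehexahydrocyclopenta[c]pyran-1(3H)-one
Conditions: DDQ, CH2Cl2/pH 7 buffer, 0 °C → rt
Reagents that add atoms: none
Why: Oxidative PMB cleavage frees the primary C10 alcohol; TBS ether, lactone and alkene are inert.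

Step 16
Reactants: 28 (R)-(+)-pulegone [(5R)-5-methyl-2-(propan-2-ylidene)cyclohexan-1-one]
Product: 30 methyl (2R)-2-methyl-5-(propan-2-ylidene)cyclopentane-1-carboxylate (methyl pulegenate; C1 epimers), via pulegone dibromide 29 (not isolated)
Conditions: Br2, AcOH/Et2O, 0 °C; then NaOMe, MeOH, reflux
Reagents that add atoms: sodium methoxide, [Na+].[O-]C
Why: Favorskii ring contraction of the dibromide followed by dehydrobromination; the methyl-bearing centre (future C4, R) is untouched.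

Step 17
Reactants: 30 methyl (2R)-2-methyl-5-(propan-2-ylidene)cyclopentane-1-carboxylate
Product: 32 methyl (1S,2R)-2-methyl-5-oxocyclopentane-1-carboxylate (trans; equilibrates via its enol), via secondary ozonide 31 (not isolated)
Conditions: O3, CH2Cl2, −78 °C; then Me2S, −78 °C → rt
Reagents that add atoms: ozone, [O-][O+]=O
Why: Ozonolysis of the tetrasubstituted alkene with reductive work-up gives the β-keto ester.

Step 18
Reactants: 32 methyl (1S,2R)-2-methyl-5-oxocyclopentane-1-carboxylate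
Product: 33 methyl (5R)-5-methyl-2-{[(trifluoromethyl)sulfonyl]oxy}cyclopent-1-ene-1-carboxylate
Conditions: Tf2O, i-Pr2NEt, CH2Cl2, −78 → 0 °C
Reagents that add atoms: trifluoromethanesulfonic anhydride, O=S(=O)(OS(=O)(=O)C(F)(F)F)C(F)(F)F
Why: O-Triflation of the enol between the two carbonyls gives the vinyl triflate; C4 is remote from the enolisation.

Step 19
Reactants: 33 methyl (5R)-5-methyl-2-{[(trifluoromethyl)sulfonyl]oxy}cyclopent-1-ene-1-carboxylate; 34 tert-butyl bromoacetate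
Product: 36 methyl (5R)-2-(2-tert-butoxy-2-oxoethyl)-5-methylcyclopent-1-ene-1-carboxylate, via Reformatsky zinc reagent 35 (not isolated)
Conditions: 34, Zn, THF, 40 °C; then 33, Pd2(dba)3 (cat.), XPhos (cat.), THF, 60 °C
Reagents that add atoms: none
Why: Reformatsky–Negishi sp2–sp3 cross-coupling replaces OTf by CH2CO2t-Bu (C10/C14) and gives the tetrasubstituted enoate.

Step 20
Reactants: 36 methyl (5R)-2-(2-tert-butoxy-2-oxoethyl)-5-methylcyclopent-1-ene-1-carboxylate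
Product: 37 methyl (1R,2R,5R)-2-(2-tert-butoxy-2-oxoethyl)-5-methylcyclopentane-1-carboxylate (all-cis)
Conditions: H2 (50 bar), 10% Pd/C, EtOAc, rt
Reagents that add atoms: none
Why: Heterogeneous hydrogenation adds H2 syn to the C1=C5 bond from the face opposite the C4 methyl, which sets C1 and C5 with all three substituents cis.

Step 21
Reactants: 37 methyl (1R,2R,5R)-2-(2-tert-butoxy-2-oxoethyl)-5-methylcyclopentane-1-carboxylate
Product: 38 tert-butyl 2-[(1R,2R,3R)-2-(hydroxymethyl)-3-methylcyclopentyl]acetate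
Conditions: LiBH4, THF/MeOH, 0 °C → rt; AcOH quench at 0 °C
Reagents that add atoms: none
Why: LiBH4 reduces the methyl ester but not the tert-butyl ester; C5 is not epimerised.

Step 22
Reactants: 38 tert-butyl 2-[(1R,2R,3R)-2-(hydroxymethyl)-3-methylcyclopentyl]acetate
Product: 39 tert-butyl 2-[(1R,2R,3R)-2-(iodomethyl)-3-methylcyclopentyl]acetate
Conditions: I2, PPh3, imidazole, CH2Cl2, 0 °C → rt
Reagents that add atoms: iodine, II
Why: Appel-type iodination of the primary alcohol (SN2 at CH2); no stereocentre is involved.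

Step 23
Reactants: 39 tert-butyl 2-[(1R,2R,3R)-2-(iodomethyl)-3-methylcyclopentyl]acetate; 40 2-methylpropanoyl chloride
Product: 42 tert-butyl 2-[(1R,2R,3R)-3-methyl-2-(3-methyl-2-oxobutyl)cyclopentyl]acetate, via alkylzinc iodide 41 (not isolated)
Conditions: Zn dust, LiCl, THF, 40 °C; then 40, Pd(PPh3)4 (cat.), THF, 0 °C → rt
Reagents that add atoms: none
Why: Zinc insertion and Pd-catalysed Negishi acylation form the C6–C7 bond; the organozinc tolerates the tert-butyl ester.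

Step 24
Reactants: 42 tert-butyl 2-[(1R,2R,3R)-3-methyl-2-(3-methyl-2-oxobutyl)cyclopentyl]acetate
Product: 43 tert-butyl 2-[(1R,2R,3R)-3-methyl-2-(3-methyl-2-methylidenebutyl)cyclopentyl]acetate
Conditions: Ph3PCH3Br, KOt-Bu, THF/PhMe, 0 → 60 °C
Reagents that add atoms: methyltriphenylphosphonium bromide, C[P+](c1ccccc1)(c1ccccc1)c1ccccc1.[Br-]
Why: Wittig methylenation of the isopropyl ketone gives the 1,1-disubstituted alkene needed for ring closure; no stereocentre is α to the ketone.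

Step 25 (key step)
Reactants: 43 tert-butyl 2-[(1R,2R,3R)-3-methyl-2-(3-methyl-2-methylidenebutyl)cyclopentyl]acetate; 44 prop-2-enal (acrolein)
Product: 47 tert-butyl 3-(acetyloxy)-2-[(1S,2R,3R)-3-methyl-2-(3-methyl-2-methylidenebutyl)cyclopentyl]pent-4-enoate (C2/C3 diastereomer mixture), via lithium ester enolate 45 (not isolated), via lithium aldolate 46 (not isolated)
Conditions: LDA, THF, −78 °C; 44, −78 °C; then Ac2O, −78 → 0 °C
Reagents that add atoms: acetic anhydride, CC(=O)OC(C)=O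
Why: Intermolecular aldol addition of the tert-butyl ester enolate to acrolein (1,2-attack) forms the C9–C10 bond and the aldolate is trapped as its acetate; the two new centres do not matter because both carbons become sp2 in step 27.

Step 26
Reactants: 47 tert-butyl 3-(acetyloxy)-2-[(1S,2R,3R)-3-methyl-2-(3-methyl-2-methylidenebutyl)cyclopentyl]pent-4-enoate
Product: 48 tert-butyl (3R,3aR,8aS)-7-(acetyloxy)-3-methyl-5-(propan-2-yl)-1,2,3,3a,4,7,8,8a-octahydroazulene-8-carboxylate (C7/C8 diastereomers)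
Conditions: Hoveyda–Grubbs II (10 mol%), PhMe (5 mM), 80 °C
Reagents that add atoms: none
Why: Ring-closing metathesis between the vinyl group and the 1,1-disubstituted alkene closes the cis-fused seven-membered ring as the trisubstituted C7=C8 alkene; ring stereocentres are untouched.

Step 27
Reactants: 48 tert-butyl (3R,3aR,8aS)-7-(acetyloxy)-3-methyl-5-(propan-2-yl)-1,2,3,3a,4,7,8,8a-octahydroazulene-8-carboxylate
Product: 49 tert-butyl (3R,3aR,8aS)-3-methyl-5-(propan-2-yl)-1,2,3,3a,4,8a-hexahydroazulene-8-carboxylate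
Conditions: DBU, CH2Cl2, rt → 40 °C
Reagents that add atoms: none
Why: E1cB loss of acetic acid from the β-acetoxy ester installs C9=C10 in conjugation with C7=C8 and the ester; C1 carries no acidic hydrogen.

Step 28
Reactants: 49 tert-butyl (3R,3aR,8aS)-3-methyl-5-(propan-2-yl)-1,2,3,3a,4,8a-hexahydroazulene-8-carboxylate
Product: 50 (3R,3aR,8aS)-3-methyl-5-(propan-2-yl)-1,2,3,3a,4,8a-hexahydroazulene-8-carboxylic acid
Conditions: TFA/CH2Cl2 (1:4), 0 °C
Reagents that add atoms: none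
Why: Acidolysis of the tert-butyl ester (loss of isobutene) gives the acid; the ester-conjugated diene is not protonated at 0 °C.

Step 29
Reactants: 27 (4aR,6S,7S,7aR)-6-{[tert-butyl(dimethyl)silyl]oxy}-7-hydroxy-7-(hydroxymethyl)-4-methylidenehexahydrocyclopenta[c]pyran-1(3H)-one; 50 (3R,3aR,8aS)-3-methyl-5-(propan-2-yl)-1,2,3,3a,4,8a-hexahydroazulene-8-carboxylic acid
Product: 52 [(4aR,6S,7S,7aR)-6-{[tert-butyl(dimethyl)silyl]oxy}-7-hydroxy-4-methylidene-1-oxooctahydrocyclopenta[c]pyran-7-yl]methyl (3R,3aR,8aS)-3-methyl-5-(propan-2-yl)-1,2,3,3a,4,8a-hexahydroazulene-8-carboxylate, via mixed anhydride 51 (not isolated)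
Conditions: 50, 2,4,6-trichlorobenzoyl chloride, Et3N, THF, rt; then 27, DMAP, PhMe, rt → 40 °C
Reagents that add atoms: none
Why: Yamaguchi esterification acylates the primary C10 alcohol only; the tertiary alcohol is inert and the C7 oxygen is silyl-protected.

Step 30
Reactants: 52 [(4aR,6S,7S,7aR)-6-{[tert-butyl(dimethyl)silyl]oxy}-7-hydroxy-4-methylidene-1-oxooctahydrocyclopenta[c]pyran-7-yl]methyl (3R,3aR,8aS)-3-methyl-5-(propan-2-yl)-1,2,3,3a,4,8a-hexahydroazulene-8-carboxylate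
Product: 53 nardostachysin
Conditions: HF·pyridine, THF/pyridine, 0 °C → rt
Reagents that add atoms: none
Why: Buffered fluoride desilylation frees the C7 hydroxyl without acyl migration or lactone opening and gives the target.

**Compound list**
1 | (1S,4R)-cis-4-acetoxycyclopent-2-en-1-ol | CC(=O)O[C@@H]1C[C@H](O)C=C1 | starting material
2 | (1R,4S)-4-{[tert-butyl(dimethyl)silyl]oxy}cyclopent-2-en-1-yl acetate | CC(=O)O[C@@H]1C[C@H](O[Si](C)(C)C(C)(C)C)C=C1 | intermediate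
3 | (1R,4S)-4-{[tert-butyl(dimethyl)silyl]oxy}cyclopent-2-en-1-ol | O[C@@H]1C[C@H](O[Si](C)(C)C(C)(C)C)C=C1 | intermediate
4 | (4S)-4-{[tert-butyl(dimethyl)silyl]oxy}cyclopent-2-en-1-one | O=C1C[C@H](O[Si](C)(C)C(C)(C)C)C=C1 | intermediate
5 | allylmagnesium bromide | C=CC[Mg]Br | starting material
6 | (1R,4S)-4-{[tert-butyl(dimethyl)silyl]oxy}-1-(prop-2-en-1-yl)cyclopent-2-en-1-ol (major C1 epimer) | C=CC[C@@]1(O)C[C@H](O[Si](C)(C)C(C)(C)C)C=C1 | intermediate
7 | (5S)-5-{[tert-butyl(dimethyl)silyl]oxy}-3-(prop-2-en-1-yl)cyclopent-2-en-1-one | C=CCC1=CC(=O)[C@@H](O[Si](C)(C)C(C)(C)C)C1 | intermediate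
8 | (4-methoxyphenyl)methanol | COc1ccc(CO)cc1 | starting material
9 | tributyl(iodomethyl)stannane | CCCC[Sn](CCCC)(CCCC)CI | starting material
10 | sodium (4-methoxyphenyl)methanolate | COc1ccc(C[O-])cc1.[Na+] | intermediate (not isolated)
11 | tributyl{[(4-methoxyphenyl)methoxy]methyl}stannane | CCCC[Sn](CCCC)(CCCC)COCc1ccc(OC)cc1 | intermediate
12 | {[(4-methoxyphenyl)methoxy]methyl}lithium | [Li]COCc1ccc(OC)cc1 | intermediate (not isolated)
13 | (1S,5S)-5-{[tert-butyl(dimethyl)silyl]oxy}-1-{[(4-methoxyphenyl)methoxy]methyl}-3-(prop-2-en-1-yl)cyclopent-2-en-1-ol | C=CCC1=C[C@](O)(COCc2ccc(OC)cc2)[C@@H](O[Si](C)(C)C(C)(C)C)C1 | intermediate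
14 | (bromomethyl)chlorodimethylsilane | C[Si](C)(Cl)CBr | starting material
15 | (bromomethyl)({(1S,5S)-5-{[tert-butyl(dimethyl)silyl]oxy}-1-{[(4-methoxyphenyl)methoxy]methyl}-3-(prop-2-en-1-yl)cyclopent-2-en-1-yl}oxy)dimethylsilane | C=CCC1=C[C@](O[Si](C)(C)CBr)(COCc2ccc(OC)cc2)[C@@H](O[Si](C)(C)C(C)(C)C)C1 | intermediate
16 | (3aR,4R,6S,6aS)-6-{[tert-butyl(dimethyl)silyl]oxy}-6a-{[(4-methoxyphenyl)methoxy]methyl}-2,2-dimethyl-4-(prop-2-en-1-yl)hexahydro-2H-cyclopenta[d][1,2]oxasilole | C=CC[C@@H]1C[C@H](O[Si](C)(C)C(C)(C)C)[C@]2(COCc3ccc(OC)cc3)O[Si](C)(C)C[C@H]12 | intermediate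
17 | (1S,2S,3R,5S)-5-{[tert-butyl(dimethyl)silyl]oxy}-2-(hydroxymethyl)-1-{[(4-methoxyphenyl)methoxy]methyl}-3-(prop-2-en-1-yl)cyclopentan-1-ol | C=CC[C@@H]1C[C@H](O[Si](C)(C)C(C)(C)C)[C@@](O)(COCc2ccc(OC)cc2)[C@@H]1CO | intermediate
18 | (1R,2S,3S,5R)-3-{[tert-butyl(dimethyl)silyl]oxy}-2-hydroxy-2-{[(4-methoxyphenyl)methoxy]methyl}-5-(prop-2-en-1-yl)cyclopentane-1-carbaldehyde | C=CC[C@@H]1C[C@H](O[Si](C)(C)C(C)(C)C)[C@@](O)(COCc2ccc(OC)cc2)[C@@H]1C=O | intermediate (not isolated)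
19 | (1R,2S,3S,5R)-3-{[tert-butyl(dimethyl)silyl]oxy}-2-hydroxy-2-{[(4-methoxyphenyl)methoxy]methyl}-5-(prop-2-en-1-yl)cyclopentane-1-carboxylic acid | C=CC[C@@H]1C[C@H](O[Si](C)(C)C(C)(C)C)[C@@](O)(COCc2ccc(OC)cc2)[C@@H]1C(=O)O | intermediate (not isolated)
20 | methyl (1R,2S,3S,5R)-3-{[tert-butyl(dimethyl)silyl]oxy}-2-hydroxy-2-{[(4-methoxyphenyl)methoxy]methyl}-5-(prop-2-en-1-yl)cyclopentane-1-carboxylate | C=CC[C@@H]1C[C@H](O[Si](C)(C)C(C)(C)C)[C@@](O)(COCc2ccc(OC)cc2)[C@@H]1C(=O)OC | intermediate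
21 | methyl (1R,2S,3S,5R)-3-{[tert-butyl(dimethyl)silyl]oxy}-5-(2,3-dihydroxypropyl)-2-hydroxy-2-{[(4-methoxyphenyl)methoxy]methyl}cyclopentane-1-carboxylate (side-chain carbinol epimers) | OCC(O)C[C@@H]1C[C@H](O[Si](C)(C)C(C)(C)C)[C@@](O)(COCc2ccc(OC)cc2)[C@@H]1C(=O)OC | intermediate (not isolated)
22 | methyl (1R,2S,3S,5S)-3-{[tert-butyl(dimethyl)silyl]oxy}-2-hydroxy-2-{[(4-methoxyphenyl)methoxy]methyl}-5-(2-oxoethyl)cyclopentane-1-carboxylate | O=CC[C@@H]1C[C@H](O[Si](C)(C)C(C)(C)C)[C@@](O)(COCc2ccc(OC)cc2)[C@@H]1C(=O)OC | intermediate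
23 | formaldehyde | C=O | starting material
24 | methyl (1R,2S,3S,5R)-3-{[tert-butyl(dimethyl)silyl]oxy}-2-hydroxy-2-{[(4-methoxyphenyl)methoxy]methyl}-5-(3-oxoprop-1-en-2-yl)cyclopentane-1-carboxylate | C=C(C=O)[C@@H]1C[C@H](O[Si](C)(C)C(C)(C)C)[C@@](O)(COCc2ccc(OC)cc2)[C@@H]1C(=O)OC | intermediate
25 | methyl (1R,2S,3S,5R)-3-{[tert-butyl(dimethyl)silyl]oxy}-2-hydroxy-5-(3-hydroxyprop-1-en-2-yl)-2-{[(4-methoxyphenyl)methoxy]methyl}cyclopentane-1-carboxylate | C=C(CO)[C@@H]1C[C@H](O[Si](C)(C)C(C)(C)C)[C@@](O)(COCc2ccc(OC)cc2)[C@@H]1C(=O)OC | intermediate (not isolated)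
26 | (4aR,6S,7S,7aR)-6-{[tert-butyl(dimethyl)silyl]oxy}-7-hydroxy-7-{[(4-methoxyphenyl)methoxy]methyl}-4-methylidenehexahydrocyclopenta[c]pyran-1(3H)-one | C=C1COC(=O)[C@@H]2[C@H]1C[C@H](O[Si](C)(C)C(C)(C)C)[C@@]2(O)COCc1ccc(OC)cc1 | intermediate
27 | (4aR,6S,7S,7aR)-6-{[tert-butyl(dimethyl)silyl]oxy}-7-hydroxy-7-(hydroxymethyl)-4-methylidenehexahydrocyclopenta[c]pyran-1(3H)-one | C=C1COC(=O)[C@@H]2[C@H]1C[C@H](O[Si](C)(C)C(C)(C)C)[C@@]2(O)CO | intermediate
28 | (R)-(+)-pulegone, (5R)-5-methyl-2-(propan-2-ylidene)cyclohexan-1-one | C[C@@H]1CCC(=C(C)C)C(=O)C1 | starting material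
29 | (5R)-2-bromo-2-(2-bromopropan-2-yl)-5-methylcyclohexan-1-one (C2 epimers) | C[C@@H]1CCC(Br)(C(C)(C)Br)C(=O)C1 | intermediate (not isolated)
30 | methyl (2R)-2-methyl-5-(propan-2-ylidene)cyclopentane-1-carboxylate (C1 epimers) | COC(=O)C1[C@H](C)CCC1=C(C)C | intermediate
31 | methyl (7R)-3,3,7-trimethyl-1,2,4-trioxaspiro[4.4]nonane-6-carboxylate (secondary ozonide of 30) | COC(=O)C1[C@H](C)CCC12OOC(C)(C)O2 | intermediate (not isolated)
32 | methyl (1S,2R)-2-methyl-5-oxocyclopentane-1-carboxylate (trans) | COC(=O)[C@H]1[C@H](C)CCC1=O | intermediate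
33 | methyl (5R)-5-methyl-2-{[(trifluoromethyl)sulfonyl]oxy}cyclopent-1-ene-1-carboxylate | COC(=O)C1=C(OS(=O)(=O)C(F)(F)F)CC[C@H]1C | intermediate
34 | tert-butyl bromoacetate | CC(C)(C)OC(=O)CBr | starting material
35 | bromo(2-tert-butoxy-2-oxoethyl)zinc | CC(C)(C)OC(=O)C[Zn]Br | intermediate (not isolated)
36 | methyl (5R)-2-(2-tert-butoxy-2-oxoethyl)-5-methylcyclopent-1-ene-1-carboxylate | COC(=O)C1=C(CC(=O)OC(C)(C)C)CC[C@H]1C | intermediate
37 | methyl (1R,2R,5R)-2-(2-tert-butoxy-2-oxoethyl)-5-methylcyclopentane-1-carboxylate (all-cis) | COC(=O)[C@@H]1[C@H](C)CC[C@@H]1CC(=O)OC(C)(C)C | intermediate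
38 | tert-butyl 2-[(1R,2R,3R)-2-(hydroxymethyl)-3-methylcyclopentyl]acetate | OC[C@@H]1[C@H](C)CC[C@@H]1CC(=O)OC(C)(C)C | intermediate
39 | tert-butyl 2-[(1R,2R,3R)-2-(iodomethyl)-3-methylcyclopentyl]acetate | IC[C@@H]1[C@H](C)CC[C@@H]1CC(=O)OC(C)(C)C | intermediate
40 | 2-methylpropanoyl chloride | CC(C)C(=O)Cl | starting material
41 | iodo{[(1R,2R,5R)-2-(2-tert-butoxy-2-oxoethyl)-5-methylcyclopentyl]methyl}zinc | I[Zn]C[C@@H]1[C@H](C)CC[C@@H]1CC(=O)OC(C)(C)C | intermediate (not isolated)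
42 | tert-butyl 2-[(1R,2R,3R)-3-methyl-2-(3-methyl-2-oxobutyl)cyclopentyl]acetate | CC(C)C(=O)C[C@@H]1[C@H](C)CC[C@@H]1CC(=O)OC(C)(C)C | intermediate
43 | tert-butyl 2-[(1R,2R,3R)-3-methyl-2-(3-methyl-2-methylidenebutyl)cyclopentyl]acetate | C=C(C(C)C)C[C@@H]1[C@H](C)CC[C@@H]1CC(=O)OC(C)(C)C | intermediate
44 | prop-2-enal (acrolein) | C=CC=O | starting material
45 | lithium enolate of 43 (O-lithio ketene acetal of the tert-butyl ester) | C=C(C(C)C)C[C@@H]1[C@H](C)CC[C@@H]1C=C(O[Li])OC(C)(C)C | intermediate (not isolated)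
46 | lithium alkoxide of tert-butyl 3-hydroxy-2-[(1S,2R,3R)-3-methyl-2-(3-methyl-2-methylidenebutyl)cyclopentyl]pent-4-enoate | C=C(C(C)C)C[C@@H]1[C@H](C)CC[C@@H]1C(C(=O)OC(C)(C)C)C(O[Li])C=C | intermediate (not isolated)
47 | tert-butyl 3-(acetyloxy)-2-[(1S,2R,3R)-3-methyl-2-(3-methyl-2-methylidenebutyl)cyclopentyl]pent-4-enoate (C2/C3 diastereomers) | C=C(C(C)C)C[C@@H]1[C@H](C)CC[C@@H]1C(C(=O)OC(C)(C)C)C(OC(C)=O)C=C | intermediate
48 | tert-butyl (3R,3aR,8aS)-7-(acetyloxy)-3-methyl-5-(propan-2-yl)-1,2,3,3a,4,7,8,8a-octahydroazulene-8-carboxylate (C7/C8 diastereomers) | CC(C)(C)OC(=O)C1C(OC(C)=O)C=C(C(C)C)C[C@@H]2[C@H](C)CC[C@H]12 | intermediate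
49 | tert-butyl (3R,3aR,8aS)-3-methyl-5-(propan-2-yl)-1,2,3,3a,4,8a-hexahydroazulene-8-carboxylate | CC(C)(C)OC(=O)C1=CC=C(C(C)C)C[C@@H]2[C@H](C)CC[C@H]12 | intermediate
50 | (3R,3aR,8aS)-3-methyl-5-(propan-2-yl)-1,2,3,3a,4,8a-hexahydroazulene-8-carboxylic acid | OC(=O)C1=CC=C(C(C)C)C[C@@H]2[C@H](C)CC[C@H]12 | intermediate
51 | (3R,3aR,8aS)-3-methyl-5-(propan-2-yl)-1,2,3,3a,4,8a-hexahydroazulene-8-carboxylic 2,4,6-trichlorobenzoic anhydride | O=C(OC(=O)c1c(Cl)cc(Cl)cc1Cl)C1=CC=C(C(C)C)C[C@@H]2[C@H](C)CC[C@H]12 | intermediate (not isolated)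
52 | [(4aR,6S,7S,7aR)-6-{[tert-butyl(dimethyl)silyl]oxy}-7-hydroxy-4-methylidene-1-oxooctahydrocyclopenta[c]pyran-7-yl]methyl (3R,3aR,8aS)-3-methyl-5-(propan-2-yl)-1,2,3,3a,4,8a-hexahydroazulene-8-carboxylate | C=C1COC(=O)[C@@H]2[C@H]1C[C@H](O[Si](C)(C)C(C)(C)C)[C@@]2(O)COC(=O)C1=CC=C(C(C)C)C[C@@H]2[C@H](C)CC[C@H]12 | intermediate
53 | nardostachysin, [(4aR,6S,7S,7aR)-6,7-dihydroxy-4-methylidene-1-oxooctahydrocyclopenta[c]pyran-7-yl]methyl (3R,3aR,8aS)-3-methyl-5-(propan-2-yl)-1,2,3,3a,4,8a-hexahydroazulene-8-carboxylate | C=C1COC(=O)[C@@H]2[C@H]1C[C@H](O)[C@@]2(O)COC(=O)C1=CC=C(C(C)C)C[C@@H]2[C@H](C)CC[C@H]12 | target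

**Totals**
Total step count: 30.
Longest linear sequence: 16 steps (1 → 53 through steps 1–5, 7–15, 29, 30); the acid branch is 13 steps (16–28) before the union.

**Three steps most likely to fail, with fallbacks**

Step 20 (hydrogenation of the tetrasubstituted enoate 36). Risk: slow reduction, double-bond migration on Pd and only moderate facial bias from one methyl group. Fallback, setting out from 36 and returning at 38: reduce the conjugated methyl ester first (DIBAL-H, CH2Cl2, −78 °C; the tert-butyl ester survives) to the allylic alcohol tert-butyl 2-[(3R)-2-(hydroxymethyl)-3-methylcyclopent-1-en-1-yl]acetate F1. Then saturate the tetrasubstituted olefin of F1 with the cationic iridium catalyst [Ir(cod)(PCy3)(py)]PF6 under H2 in CH2Cl2, which reduces such olefins without migration and again from the face opposite the methyl. This gives 38 directly and bypasses 37.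

Step 26 (ring-closing metathesis to the isopropyl-bearing trisubstituted alkene). Risk: the α-branched 1,1-disubstituted olefin may not engage. Fallback, setting out from ketone 42 and returning at 49, closes the ring at C9=C10 instead:
- Allylate the ketone (allylmagnesium bromide, THF, −78 °C) to tert-butyl 2-{(1R,2R,3R)-2-[2-hydroxy-2-(propan-2-yl)pent-4-en-1-yl]-3-methylcyclopentyl}acetate F2.
- Convert the acetate arm into an acrylate: LDA (2.2 equiv) and Eschenmoser's salt give the Mannich base tert-butyl 3-(dimethylamino)-2-{(1S,2R,3R)-2-[2-hydroxy-2-(propan-2-yl)pent-4-en-1-yl]-3-methylcyclopentyl}propanoate F3; MeI gives the trimethylammonium iodide F4; DBU gives tert-butyl 2-{(1S,2R,3R)-2-[2-hydroxy-2-(propan-2-yl)pent-4-en-1-yl]-3-methylcyclopentyl}prop-2-enoate F5.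
- Ring-closing metathesis of F5 (Grubbs II, PhMe, 80 °C) gives tert-butyl (3R,3aR,8aS)-5-hydroxy-3-methyl-5-(propan-2-yl)-1,2,3,3a,4,5,6,8a-octahydroazulene-8-carboxylate F6.
- Dehydrate the tertiary alcohol toward the activated C8–H (SOCl2, pyridine, 0 °C) to reach 49.

Step 29 (esterification of a hindered dienoic acid with a neopentylic primary alcohol next to a free tertiary alcohol). Risk: slow acylation or acyl scrambling. Fallback, setting out from diol 27 and returning at 52, makes the C10–O bond by epoxide opening instead of acyl transfer: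
- Tosylate the primary hydroxyl selectively (TsCl, Et3N, cat. Bu2SnO, CH2Cl2) to [(4aR,6S,7S,7aR)-6-{[tert-butyl(dimethyl)silyl]oxy}-7-hydroxy-4-methylidene-1-oxooctahydrocyclopenta[c]pyran-7-yl]methyl 4-methylbenzenesulfonate F7.
- Close the spiro-epoxide with DBU (retention at C8) to (4aR,6S,7S,7aR)-6-{[tert-butyl(dimethyl)silyl]oxy}-4-methylidenehexahydro-1H-spiro[cyclopenta[c]pyran-7,2'-oxiran]-1-one F8.
- Open F8 at its CH2 terminus with the caesium salt of acid 50 (Cs2CO3, DMF, 60 °C) to give 52.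

**Further compounds**
F1 | step 20 | tert-butyl 2-[(3R)-2-(hydroxymethyl)-3-methylcyclopent-1-en-1-yl]acetate | OCC1=C(CC(=O)OC(C)(C)C)CC[C@H]1C
F2 | step 26 | tert-butyl 2-{(1R,2R,3R)-2-[2-hydroxy-2-(propan-2-yl)pent-4-en-1-yl]-3-methylcyclopentyl}acetate (carbinol epimers) | C=CCC(O)(C(C)C)C[C@@H]1[C@H](C)CC[C@@H]1CC(=O)OC(C)(C)C
F3 | step 26 | tert-butyl 3-(dimethylamino)-2-{(1S,2R,3R)-2-[2-hydroxy-2-(propan-2-yl)pent-4-en-1-yl]-3-methylcyclopentyl}propanoate | C=CCC(O)(C(C)C)C[C@@H]1[C@H](C)CC[C@@H]1C(CN(C)C)C(=O)OC(C)(C)C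
F4 | step 26 | {3-tert-butoxy-2-[(1S,2R,3R)-2-(2-hydroxy-2-isopropylpent-4-en-1-yl)-3-methylcyclopentyl]-3-oxopropyl}trimethylammonium iodide | C=CCC(O)(C(C)C)C[C@@H]1[C@H](C)CC[C@@H]1C(C[N+](C)(C)C)C(=O)OC(C)(C)C.[I-]
F5 | step 26 | tert-butyl 2-{(1S,2R,3R)-2-[2-hydroxy-2-(propan-2-yl)pent-4-en-1-yl]-3-methylcyclopentyl}prop-2-enoate | C=CCC(O)(C(C)C)C[C@@H]1[C@H](C)CC[C@@H]1C(=C)C(=O)OC(C)(C)C
F6 | step 26 | tert-butyl (3R,3aR,8aS)-5-hydroxy-3-methyl-5-(propan-2-yl)-1,2,3,3a,4,5,6,8a-octahydroazulene-8-carboxylate | CC(C)(C)OC(=O)C1=CCC(O)(C(C)C)C[C@@H]2[C@H](C)CC[C@H]12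
F7 | step 29 | [(4aR,6S,7S,7aR)-6-{[tert-butyl(dimethyl)silyl]oxy}-7-hydroxy-4-methylidene-1-oxooctahydrocyclopenta[c]pyran-7-yl]methyl 4-methylbenzenesulfonate | C=C1COC(=O)[C@@H]2[C@H]1C[C@H](O[Si](C)(C)C(C)(C)C)[C@@]2(O)COS(=O)(=O)c1ccc(C)cc1
F8 | step 29 | (4aR,6S,7S,7aR)-6-{[tert-butyl(dimethyl)silyl]oxy}-4-methylidenehexahydro-1H-spiro[cyclopenta[c]pyran-7,2'-oxiran]-1-one | C=C1COC(=O)[C@@H]2[C@H]1C[C@H](O[Si](C)(C)C(C)(C)C)[C@@]23CO3
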